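## Structural features

The target is a biflavonoid: a (2S)-naringenin unit (benzo ring A, dihydropyranone ring C, 4-hydroxyphenyl ring B on C2) is bonded through C6 of its ring A to C8'' of an apigenin unit, an intact flavone. The C6–C8'' bond is a biaryl axis with an oxygen on each of its four ortho positions (5-OH, 7-OH, 7''-OH and the pyranone O1''), so it is crowded and slow to rotate; it carries no descriptor. C2 is the only stereocentre and has no stereogenic neighbour, so its configuration must come from a reagent or catalyst. The fragile points are the flavanone ring (it opens by retro-oxa-Michael reaction under base and then loses C2), the benzylic C2–O1 ether, the C2''=C3'' bond of the flavone under hydrogenation, and six free phenols that are best kept masked to the end. The real difficulties are three: forging the tetra-ortho-substituted biaryl bond, attaching ring C on the 6-linked and not the 8-linked side of a phloroglucinol-type ring A, and controlling a lone benzylic ether stereocentre. The key step uses the fact that ring C is a benzo-fused oxacycle: O1–C2 and C3–C4 lie on either side of a C2–C3 unit that maps onto a styrene, C8a–O1 and C4a–C4 map onto an ortho-quinone methide of ring A, and C4, benzylic to the trioxygenated ring A, can be raised to the ketone afterwards.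

## Logic of the disconnections

**18 to 17.** The six phenolic O–H bonds are traced back to six O–benzyl bonds. One kind of protecting group allows one final operation under neutral conditions, which spares the base-sensitive C2. The forward step must stop before the C2''=C3'' bond, the C4 ketone or the C2–O1 bond is reduced.

**17 to 16 to 15.** The C4=O bond is removed in two stages, first to the C4–OH of 16 and then to the CH2 of 15. This is the price of the cycloaddition, whose methide carbon arrives as CH2; in return ring C becomes a plain chroman ring. Forward, a hydride acceptor must take C4–H (cation stabilised by O1, O5 and O7) and not C2–H or an OCH2Ph hydrogen, and the second oxidation must not be basic.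

**15 to 11 and 13 (through 14).** O1–C2 and C3–C4 are cut together. One convergent step then accounts for ring C, two skeletal bonds and the only stereocentre, and leaves 11 and 13.
- 15 carries six benzyl ethers (two on ring A, one on ring B, three on the flavone); calling it a penta-O-benzyl compound would miscount, since 11 brings five and 13 the sixth.
- The design of 11 fixes the regiochemistry: only the hydroxyl para to the biaryl bond is free and the other oxygen next to the CH2OH group is benzylated, so a single methide 14 can form and the flavone ends on C6.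
- The forward step needs regiocontrol (given by polarity), suppression of self-alkylation of the electron-rich ring (excess 13, slow addition of 11), and facial control at C2 by the chiral acid, which is the open question.

**13 to 12.** The C=C bond is cut to a carbonyl and a one-carbon ylide. 12 is a catalogue compound, so ring B costs one step.

**11 to 10 to 9.** After adjusting CH2OH to CHO, the aryl–C4 bond is cut. The two positions ortho to the hydroxyl of 9 are equivalent, so ortho-formylation can give only one constitution, and it is the one that leads to the 6-linkage. The forward steps must place carbon strictly ortho to OH, only once, and reduce the aldehyde without touching the flavone carbonyl. From 10 on the axis is stereogenic.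

**9 to 8 to 3 and 7.** The silyl ether is restored on the one oxygen that must differ from the benzylated ones, and the biaryl C–C bond is cut. This halves the molecule into a flavone iodide and a phloroglucinol boronate. The forward step is a tetra-ortho-substituted Suzuki coupling with a boronate prone to protodeboronation.

**7 to 6 to 5 to 4.** The C–B bond goes back to the C–Li bond of 6, that to the C–H bond of 5, and the O–Si bond to 4, a catalogue compound. The position between the two benzyloxy groups must be metalated selectively; the bulky silyloxy group is chosen because it does not direct.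

**3 to 2 to 1.** The C8''–I bond and then three O–benzyl bonds are cut. 1 supplies the complete flavone, so this half needs no ring synthesis. Iodination must go to C8'' and not C6''; that is why the chelated 5''-hydroxyl is benzylated as well.

## Other disconnections considered

**Alternative 1:** The cut goes through ring A of the flavone: C8''–C8a'', C7''–C8'', C5''–C6'' and C4a''–C5'' are made in one benzannulation, and the interflavonoid bond is already present in the aryl diazo ketone A2 as a bond from the phloroglucinol ring to the diazo carbon.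
- Forward step: A2 loses nitrogen and the pyranonyl group migrates (Wolff rearrangement, making C8''–C8a''). The aryl(pyranonyl)ketene adds benzyl ethynyl ether A3 in a [2+2] sense, and the cyclobutenone opens (4π) and recloses (6π) onto the pyranone to give the 5''-hydroxyflavone A1.
- In its favour: the crowded biaryl is never made by cross-coupling, the polarity of the ynol ether places 7''-O and 5''-OH without ambiguity, and the 5''-hydroxyl emerges free and distinct.
- Against it here: A2 is itself a demanding target (a 6-aryl-4-oxopyran-2-carbonyl unit joined to a diazo carbon flanked by two ortho benzyloxy groups). Benzyl alkynyl ethers such as A3 are a thermally fragile class that tends to rearrange to ketenes at or below the temperatures such cascades need. 6π closure onto a 4-pyranone double bond has thinner precedent than closure onto carbocyclic vinyl partners.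
- Comparison: on the biaryl bond the alternative is the better idea, because a ring synthesis replaces a tetra-ortho-substituted coupling. On mechanism it packs four bond formations into one metal-free pericyclic cascade, which offers more ways to fail than an iodination and a coupling. On step economy it is worse: A1 still needs benzylation of the 5''-hydroxyl and loss of the methoxymethyl group to reach 9, everything from step 6 on (including the C2 problem) is unchanged, and the chosen plan buys the whole flavone as 1.

**Alternative 2:** The cut goes through the pyranone ring of the flavone: C4a''–C4'', C4''–C3'' and O1''–C2''.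
- Forward step: the biaryl ortho-iodophenol A5, carbon monoxide A7 and 4-(benzyloxy)phenylacetylene A6 are joined by a palladium–phosphine catalyst and a secondary amine (carbonylative Sonogashira coupling, then addition of the phenol to the ynone) to give A4.
- In its favour: this is dependable flavone chemistry. It does not rely on the C8'' over C6'' preference of step 2 or on forcing a benzyl group onto a chelated hydroxyl, and on those points it is the better plan. A4 has the same structure as 8, so the later steps would be identical; there the two plans are equal.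
- Against it here: the hindered biaryl bond is not avoided but moved into A5, where it must be made between two electron-rich phloroglucinol rings, one of which also needs a free hydroxyl, an iodine and two benzyl ethers in a defined pattern. 5-exo closure to an aurone competes with 6-endo closure to the flavone in this type of annulation. A toxic gas must be handled.
- Comparison: structurally the two plans meet at the same compound. Mechanistically the annulation is well understood but hinges on the ring-size choice in its closing step, where the chosen plan has only an electrophilic substitution and a coupling. In step count the alternative is clearly longer, because 1 already contains the pyranone and ring B that the annulation would build.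

**Alternative 3:** The cut is the C2–C3 bond of the flavanone.
- Forward step: a chiral carboxylate complex of divalent rhodium decomposes the diazomethyl ketone A9, and the carbene inserts into a benzylic C–H bond of the ortho 4-benzyloxybenzyl ether, closing ring C and setting C2 to give A8.
- In its favour: ring C is made at the ketone oxidation level, so steps 10 and 11 and the risk of over-oxidation would vanish; this is a real advantage over the chosen plan. The stereo-determining event is intramolecular, and asymmetric carbene insertion next to an ether oxygen is an established class. On precedent for enantiocontrol the two plans are about equal: each relies on asymmetric catalysis that is established for relatives and untested for the case at hand.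
- Against it here: closing a six-membered ring runs against the usual preference of such carbenes for five-membered transition states. Attack of the carbene on the ether oxygen, followed by a [1,2]-shift of the 4-benzyloxybenzyl group from the oxonium ylide, would give a benzofuranone, and it is favoured by exactly the electron-rich benzyl group that the target requires. The 5-oxygen must be silylated so that no second benzylic ether C–H is on offer. Ring A of A9 carries three different oxygen substituents and an acyl group in a fixed pattern relative to the biaryl bond, so the 6-versus-8 question that the symmetric phenol 9 answers for free returns as a protecting-group problem.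
- Comparison: on structure the alternative is better after the key step (no C4 oxidation) and worse before it (a long, regiochemically delicate route to A9 with a diazomethane-type acylation). On mechanism both need a catalyst to choose a face at a benzylic carbon, but the carbene has more competing channels than the quinone methide, whose main side reaction is oligomerisation. In total step count the chosen plan should be shorter.

Key step: step 9

Assumption: the C6–C8'' axis has no descriptor in the target, so only C2 is controlled; from 10 onward the compounds are expected to be mixtures of rotamers about this hindered axis and are carried as such.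

## Route

Step 1
Reactants: 1 apigenin
Product: 2 5,7,4'-tri-O-benzylapigenin
Conditions: BnBr (4 equiv), K2CO3, Bu4NI (cat.), DMF, 80 °C
Reagents that add atoms: benzyl bromide, BrCc1ccccc1
Why: Williamson etherification of all three phenols; the chelated 5-hydroxyl reacts last and needs heat, excess halide and iodide catalysis, and it must be capped because a free 5-OH would direct the coming iodination to C6.

Step 2
Reactants: 2 5,7,4'-tri-O-benzylapigenin
Product: 3 8-iodo-5,7,4'-tri-O-benzylapigenin
Conditions: I2 (1.05 equiv), CF3CO2Ag, CH2Cl2, 0 °C to rt, dark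
Reagents that add atoms: iodine, [I][I]
Why: Electrophilic aromatic iodination by the iodonium source formed from I2 and CF3CO2Ag; in 5,7-dialkoxyflavones this reagent pair is known to substitute C8 in preference to C6, which lies between two alkoxy groups, and one equivalent leaves the less activated ring B alone.

Step 3
Reactants: 4 3,5-bis(benzyloxy)phenol
Product: 5 [3,5-bis(benzyloxy)phenoxy]triisopropylsilane
Conditions: TIPSCl, imidazole, DMF, rt
Reagents that add atoms: chlorotriisopropylsilane, CC(C)[Si](Cl)(C(C)C)C(C)C
Why: Standard silylation of the one free phenol; the triisopropylsilyl ether survives n-BuLi, has no directing power of its own and can later be removed without touching benzyl ethers.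

Step 4
Reactants: 5 [3,5-bis(benzyloxy)phenoxy]triisopropylsilane
Product: 7 2-[2,6-bis(benzyloxy)-4-(triisopropylsilyloxy)phenyl]-4,4,5,5-tetramethyl-1,3,2-dioxaborolane, via aryllithium 6 (not isolated)
Conditions: n-BuLi, THF, 0 °C; then 2-isopropoxy-4,4,5,5-tetramethyl-1,3,2-dioxaborolane, −78 °C to rt; aq. NH4Cl
Reagents that add atoms: 2-isopropoxy-4,4,5,5-tetramethyl-1,3,2-dioxaborolane, CC(C)OB1OC(C)(C)C(C)(C)O1
Why: Directed ortho-metalation: the aromatic C–H between the two benzyloxy groups is the only one flanked by two coordinating ether oxygens, the hindered silyloxy group does not direct, and the aryllithium is trapped by the borate to give the pinacol ester directly.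

Step 5
Reactants: 3 8-iodo-5,7,4'-tri-O-benzylapigenin; 7 2-[2,6-bis(benzyloxy)-4-(triisopropylsilyloxy)phenyl]-4,4,5,5-tetramethyl-1,3,2-dioxaborolane
Product: 9 8-[2,6-bis(benzyloxy)-4-hydroxyphenyl]-5,7,4'-tri-O-benzylapigenin, via silyl biaryl 8 (not isolated)
Conditions: Pd(OAc)2 (5 mol %), 2-dicyclohexylphosphino-2',6'-dimethoxybiphenyl (SPhos), K3PO4, 7 (1.5 equiv), toluene/H2O, 100 °C; then Bu4NF, THF, rt; aq. NH4Cl
Reagents that add atoms: none
Why: Suzuki–Miyaura coupling; the bulky, electron-rich biarylphosphine is the ligand class developed for tetra-ortho-substituted biaryls and 2,6-dialkoxyaryl boron partners, and an excess of 7 offsets protodeboronation. Fluoride then cleaves the aryl silyl ether in the same flask, benzyl ethers being inert to it.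

Step 6
Reactants: 9 8-[2,6-bis(benzyloxy)-4-hydroxyphenyl]-5,7,4'-tri-O-benzylapigenin
Product: 10 2,4-bis(benzyloxy)-6-hydroxy-3-(5,7,4'-tri-O-benzylapigenin-8-yl)benzaldehyde
Conditions: MgCl2, Et3N, (CH2O)n, MeCN, reflux; dil. HCl work-up
Reagents that add atoms: paraformaldehyde (reacts as formaldehyde), C=O
Why: Magnesium-mediated ortho-formylation (Casnati–Skattebøl reaction): formaldehyde is delivered within the magnesium phenoxide chelate, so carbon enters only ortho to the free hydroxyl, and a second equivalent of formaldehyde oxidises the benzylic alkoxide to the aldehyde. Both ortho positions of 9 are equivalent, so a single constitution results; from here on the biaryl axis is stereogenic and the material is racemic about it.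

Step 7
Reactants: 10 2,4-bis(benzyloxy)-6-hydroxy-3-(5,7,4'-tri-O-benzylapigenin-8-yl)benzaldehyde
Product: 11 3,5-bis(benzyloxy)-2-(hydroxymethyl)-4-(5,7,4'-tri-O-benzylapigenin-8-yl)phenol
Conditions: NaBH4, THF/MeOH, 0 °C
Reagents that add atoms: none
Why: Borohydride reduction of an aromatic aldehyde; the flavone carbonyl, a vinylogous ester, and the benzyl ethers are inert at 0 °C. Cold, neutral work-up and prompt use are advised because 11 ionises easily.

Step 8
Reactants: 12 4-(benzyloxy)benzaldehyde
Product: 13 4-(benzyloxy)styrene
Conditions: Ph3PCH3Br, KOtBu, THF, 0 °C to rt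
Reagents that add atoms: methyltriphenylphosphonium bromide, C[P+](c1ccccc1)(c1ccccc1)c1ccccc1.[Br-]
Why: Wittig methylenation with the non-stabilised ylide; no stereochemistry is involved and the benzyl ether is inert.

Step 9
Reactants: 11 3,5-bis(benzyloxy)-2-(hydroxymethyl)-4-(5,7,4'-tri-O-benzylapigenin-8-yl)phenol; 13 4-(benzyloxy)styrene
Product: 15 (2S)-5,7-bis(benzyloxy)-2-[4-(benzyloxy)phenyl]-6-(5,7,4'-tri-O-benzylapigenin-8-yl)chroman, via ortho-quinone methide 14 (not isolated)
Conditions: 3,3'-bis(2,4,6-triisopropylphenyl)-1,1'-binaphthyl-2,2'-diyl hydrogen phosphate (10 mol %, the enantiomer that gives 2S), 13 (3 equiv), 4 Å molecular sieves, toluene, 0 °C to rt, slow addition of 11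
Reagents that add atoms: none
Why: Proposed new method: the chiral acid protonates the benzylic hydroxyl of 11, water leaves with help from the ortho and para oxygens of ring A, and methide 14 stays hydrogen-bonded (or ion-paired as the hydroxybenzyl cation) to the chiral phosphate; the terminal carbon of 13 attacks the methide carbon (C3–C4) and the phenolic oxygen closes onto the developing 4-benzyloxybenzylic cation (O1–C2) within the same ion pair. The closest known reaction type is the inverse-electron-demand oxa-Diels–Alder reaction of ortho-quinone methides with styrenes, known as a racemic route to flavans, together with chiral phosphoric acid catalysed [4+2] additions of such methides to alkenes that carry a hydrogen-bond donor; what is new is asking the chiral anion alone to tell apart the faces of a styrene without such a handle. Ring C closes in an intermolecular, asynchronous [4+2] mode, C3–C4 first and O1–C2 second. C2 is set under catalyst control by the chiral pocket around the ion pair; which antipode of the acid gives 2S has to be established, and both are available. Regiochemistry (aryl on C2, not C3) follows from polarity: the nucleophilic CH2 of the styrene meets the electrophilic methide carbon, and positive charge develops where the 4-benzyloxyphenyl group stabilises it. Only one methide can form because only the oxygen para to the biaryl bond is free, which fixes the 6-linkage. Excess 13 and slow addition of 11 keep the methide from alkylating the free ring position of another molecule, and the remote biaryl axis is expected only to give rotamers of one C2 configuration.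

Step 10
Reactants: 15 (2S)-5,7-bis(benzyloxy)-2-[4-(benzyloxy)phenyl]-6-(5,7,4'-tri-O-benzylapigenin-8-yl)chroman
Product: 16 (2S)-5,7-bis(benzyloxy)-2-[4-(benzyloxy)phenyl]-6-(5,7,4'-tri-O-benzylapigenin-8-yl)chroman-4-ol (both C4 epimers)
Conditions: DDQ (1.2 equiv), CH2Cl2/H2O, 0 °C to rt, dark
Reagents that add atoms: water, O
Why: DDQ abstracts hydride from C4 (benzylic C–H oxidation), the site whose cation is stabilised by O1 and by the 5- and 7-benzyloxy groups, and water captures the cation; this is the known C4 functionalisation of 5,7-dialkoxyflavans. The new C4 centre forms as a mixture and is removed in step 11; C2 is not involved as long as exactly one hydride is taken.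

Step 11
Reactants: 16 (2S)-5,7-bis(benzyloxy)-2-[4-(benzyloxy)phenyl]-6-(5,7,4'-tri-O-benzylapigenin-8-yl)chroman-4-ol
Product: 17 (2S)-5,7-bis(benzyloxy)-2-[4-(benzyloxy)phenyl]-6-(5,7,4'-tri-O-benzylapigenin-8-yl)chroman-4-one
Conditions: Dess–Martin periodinane, NaHCO3, CH2Cl2, 0 °C to rt
Reagents that add atoms: none
Why: Dess–Martin oxidation of the secondary benzylic alcohol under buffered, non-basic conditions, so the flavanone cannot open by retro-oxa-Michael reaction and C2 keeps its configuration.

Step 12
Reactants: 17 (2S)-5,7-bis(benzyloxy)-2-[4-(benzyloxy)phenyl]-6-(5,7,4'-tri-O-benzylapigenin-8-yl)chroman-4-one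
Product: 18 (2S)-5,7-dihydroxy-2-(4-hydroxyphenyl)-6-[5,7-dihydroxy-2-(4-hydroxyphenyl)-4-oxo-4H-chromen-8-yl]chroman-4-one (target)
Conditions: H2 (1 atm), Pd/C, THF/MeOH, rt
Reagents that add atoms: none
Why: Hydrogenolysis of the six benzyl ethers over palladium under neutral conditions; aryl benzyl ethers should be cleaved faster than the pyranone C2''=C3'' bond is saturated or the C2–O1 bond is broken, so the reaction is to be stopped once the uptake for six ethers is reached.

## Compound list

1 | apigenin, 5,7-dihydroxy-2-(4-hydroxyphenyl)-4H-chromen-4-one | O=c1cc(-c2ccc(O)cc2)oc2cc(O)cc(O)c12 | starting material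
2 | 5,7-bis(benzyloxy)-2-[4-(benzyloxy)phenyl]-4H-chromen-4-one (5,7,4'-tri-O-benzylapigenin) | O=c1cc(-c2ccc(OCc3ccccc3)cc2)oc2cc(OCc3ccccc3)cc(OCc3ccccc3)c12 | intermediate
3 | 5,7-bis(benzyloxy)-2-[4-(benzyloxy)phenyl]-8-iodo-4H-chromen-4-one | O=c1cc(-c2ccc(OCc3ccccc3)cc2)oc2c(I)c(OCc3ccccc3)cc(OCc3ccccc3)c12 | intermediate
4 | 3,5-bis(benzyloxy)phenol | Oc1cc(OCc2ccccc2)cc(OCc2ccccc2)c1 | starting material
5 | [3,5-bis(benzyloxy)phenoxy]triisopropylsilane | CC(C)[Si](Oc1cc(OCc2ccccc2)cc(OCc2ccccc2)c1)(C(C)C)C(C)C | intermediate
6 | [2,6-bis(benzyloxy)-4-(triisopropylsilyloxy)phenyl]lithium (not isolated) | [Li]c1c(OCc2ccccc2)cc(O[Si](C(C)C)(C(C)C)C(C)C)cc1OCc1ccccc1 | intermediate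
7 | 2-[2,6-bis(benzyloxy)-4-(triisopropylsilyloxy)phenyl]-4,4,5,5-tetramethyl-1,3,2-dioxaborolane | CC1(C)OB(c2c(OCc3ccccc3)cc(O[Si](C(C)C)(C(C)C)C(C)C)cc2OCc2ccccc2)OC1(C)C | intermediate
8 | 5,7-bis(benzyloxy)-2-[4-(benzyloxy)phenyl]-8-[2,6-bis(benzyloxy)-4-(triisopropylsilyloxy)phenyl]-4H-chromen-4-one (not isolated) | O=c1cc(-c2ccc(OCc3ccccc3)cc2)oc2c(-c3c(OCc4ccccc4)cc(O[Si](C(C)C)(C(C)C)C(C)C)cc3OCc3ccccc3)c(OCc3ccccc3)cc(OCc3ccccc3)c12 | intermediate
9 | 5,7-bis(benzyloxy)-2-[4-(benzyloxy)phenyl]-8-[2,6-bis(benzyloxy)-4-hydroxyphenyl]-4H-chromen-4-one | O=c1cc(-c2ccc(OCc3ccccc3)cc2)oc2c(-c3c(OCc4ccccc4)cc(O)cc3OCc3ccccc3)c(OCc3ccccc3)cc(OCc3ccccc3)c12 | intermediate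
10 | 2,4-bis(benzyloxy)-3-{5,7-bis(benzyloxy)-2-[4-(benzyloxy)phenyl]-4-oxo-4H-chromen-8-yl}-6-hydroxybenzaldehyde (racemic about the axis) | O=Cc1c(O)cc(OCc2ccccc2)c(-c2c(OCc3ccccc3)cc(OCc3ccccc3)c3c(=O)cc(-c4ccc(OCc5ccccc5)cc4)oc23)c1OCc1ccccc1 | intermediate
11 | 3,5-bis(benzyloxy)-2-(hydroxymethyl)-4-{5,7-bis(benzyloxy)-2-[4-(benzyloxy)phenyl]-4-oxo-4H-chromen-8-yl}phenol | OCc1c(O)cc(OCc2ccccc2)c(-c2c(OCc3ccccc3)cc(OCc3ccccc3)c3c(=O)cc(-c4ccc(OCc5ccccc5)cc4)oc23)c1OCc1ccccc1 | intermediate
12 | 4-(benzyloxy)benzaldehyde | O=Cc1ccc(OCc2ccccc2)cc1 | starting material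
13 | 1-(benzyloxy)-4-ethenylbenzene (4-benzyloxystyrene) | C=Cc1ccc(OCc2ccccc2)cc1 | intermediate
14 | 8-[2,6-bis(benzyloxy)-3-methylidene-4-oxocyclohexa-1,5-dien-1-yl]-5,7-bis(benzyloxy)-2-[4-(benzyloxy)phenyl]-4H-chromen-4-one (ortho-quinone methide, not isolated) | C=C1C(=O)C=C(OCc2ccccc2)C(-c2c(OCc3ccccc3)cc(OCc3ccccc3)c3c(=O)cc(-c4ccc(OCc5ccccc5)cc4)oc23)=C1OCc1ccccc1 | intermediate
15 | (2S)-5,7-bis(benzyloxy)-2-[4-(benzyloxy)phenyl]-6-{5,7-bis(benzyloxy)-2-[4-(benzyloxy)phenyl]-4-oxo-4H-chromen-8-yl}-3,4-dihydro-2H-chromene (hexa-O-benzyl flavan) | C1C[C@@H](c2ccc(OCc3ccccc3)cc2)Oc2cc(OCc3ccccc3)c(-c3c(OCc4ccccc4)cc(OCc4ccccc4)c4c(=O)cc(-c5ccc(OCc6ccccc6)cc5)oc34)c(OCc3ccccc3)c21 | intermediate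
16 | (2S)-5,7-bis(benzyloxy)-2-[4-(benzyloxy)phenyl]-6-{5,7-bis(benzyloxy)-2-[4-(benzyloxy)phenyl]-4-oxo-4H-chromen-8-yl}-3,4-dihydro-2H-chromen-4-ol (C4 not defined, both epimers) | OC1C[C@@H](c2ccc(OCc3ccccc3)cc2)Oc2cc(OCc3ccccc3)c(-c3c(OCc4ccccc4)cc(OCc4ccccc4)c4c(=O)cc(-c5ccc(OCc6ccccc6)cc5)oc34)c(OCc3ccccc3)c21 | intermediate
17 | (2S)-5,7-bis(benzyloxy)-2-[4-(benzyloxy)phenyl]-6-{5,7-bis(benzyloxy)-2-[4-(benzyloxy)phenyl]-4-oxo-4H-chromen-8-yl}-2,3-dihydro-4H-chromen-4-one (hexa-O-benzyl target) | O=C1C[C@@H](c2ccc(OCc3ccccc3)cc2)Oc2cc(OCc3ccccc3)c(-c3c(OCc4ccccc4)cc(OCc4ccccc4)c4c(=O)cc(-c5ccc(OCc6ccccc6)cc5)oc34)c(OCc3ccccc3)c21 | intermediate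
18 | (2S)-5,7-dihydroxy-2-(4-hydroxyphenyl)-6-[5,7-dihydroxy-2-(4-hydroxyphenyl)-4-oxo-4H-chromen-8-yl]-2,3-dihydro-4H-chromen-4-one | O=C1C[C@@H](c2ccc(O)cc2)Oc2cc(O)c(-c3c(O)cc(O)c4c(=O)cc(-c5ccc(O)cc5)oc34)c(O)c21 | target

## Step count and least certain steps

Total: 12 steps. Longest linear sequence: 9 steps (1 to 18 through steps 1, 2, 5, 6, 7, 9, 10, 11, 12; the branch from 4 through steps 3, 4, 5 and onward is equally long).

**Step 9 (key step).** What is most likely to go wrong is poor facial selectivity. The stereocentre forms at the styrene carbon farthest from the hydrogen bond that holds the methide to the catalyst, and 13 has no group with which to dock. Loss of material by self-alkylation of the methide at the free ring position, and partial quenching of the acid by the basic flavone carbonyl, are secondary worries. The fallback uses known chemistry and a different logic (reagent-controlled ketone reduction, then an invertive ring closure); it sets out from 10 and comes back at 15. Claisen–Schmidt condensation of 10 with 4'-(benzyloxy)acetophenone (KOH, EtOH/THF) should give the chalcone (E)-1-[4-(benzyloxy)phenyl]-3-[2,4-bis(benzyloxy)-6-hydroxy-3-(5,7,4'-tri-O-benzylapigenin-8-yl)phenyl]prop-2-en-1-one F1. Conjugate reduction with [(Ph3P)CuH]6, which should leave the far less electrophilic flavone enone alone, gives the saturated ketone 1-[4-(benzyloxy)phenyl]-3-[2,4-bis(benzyloxy)-6-hydroxy-3-(5,7,4'-tri-O-benzylapigenin-8-yl)phenyl]propan-1-one F2. Corey–Bakshi–Shibata reduction with the (S)-methyl oxazaborolidine and BH3·SMe2 gives the carbinol (1R)-1-[4-(benzyloxy)phenyl]-3-[2,4-bis(benzyloxy)-6-hydroxy-3-(5,7,4'-tri-O-benzylapigenin-8-yl)phenyl]propan-1-ol F3. Mitsunobu etherification (PPh3, DIAD, THF, 0 °C) then closes ring C with inversion to (2S)-15; the reaction is kept cold because an alkoxybenzylic carbinol can ionise and erode the inversion.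

**Step 10.** The likely failure is over-oxidation: the C4 cation can lose H3 to give a flav-3-ene, which a second equivalent of quinone would take on to a flavylium ion and so erase C2; hydride loss from C2 itself, also benzylic and next to oxygen, leads to the same damage. The fallback builds ring C at the ketone level and sets C2 by conjugate arylation, so no C–H oxidation is needed; it sets out from 10 and comes back at 17. Addition of HC≡CMgBr (excess, THF, −78 to 0 °C) should give the propargylic alcohol 1-[2,4-bis(benzyloxy)-6-hydroxy-3-(5,7,4'-tri-O-benzylapigenin-8-yl)phenyl]prop-2-yn-1-ol F4. MnO2 oxidises it to the ynone 1-[2,4-bis(benzyloxy)-6-hydroxy-3-(5,7,4'-tri-O-benzylapigenin-8-yl)phenyl]prop-2-yn-1-one F5. Et2NH adds to the ynone and the enaminone cyclises on mild acid treatment to the chromone 5,7-bis(benzyloxy)-6-(5,7,4'-tri-O-benzylapigenin-8-yl)-4H-chromen-4-one F6. Rhodium-catalysed asymmetric 1,4-addition of 4-(benzyloxy)phenylboronic acid ([Rh(OH)(cod)]2 with a chiral biaryl bisphosphine, toluene/H2O; Hayashi–Miyaura reaction, known for chromones) then gives (2S)-17, the ligand antipode being chosen for that sense.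

**Step 5.** The likely failure is protodeboronation of the electron-rich, doubly ortho-substituted boronate outrunning a slow transmetalation at a tetra-ortho-substituted biaryl. The fallback changes the organometallic partner (Negishi coupling); it sets out from 5 and 3 and comes back at 9. Lithiation of 5 as in step 4 gives 6, which ZnCl2 converts into the arylzinc [2,6-bis(benzyloxy)-4-(triisopropylsilyloxy)phenyl]zinc chloride F7. Coupling with 3 (Pd2(dba)3 as the source of zerovalent palladium, SPhos, THF, 60 °C) gives 8, and Bu4NF gives 9; an arylzinc halide should tolerate the flavone carbonyl.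

**Step 4.** The likely failure is deprotonation at a benzylic OCH2 position followed by [1,2]-Wittig rearrangement, in competition with ring metalation. The fallback makes the carbon–metal bond by halogen–metal exchange; it sets out from 5 and comes back at 7. Bromination of 5 with N-bromosuccinimide (MeCN, 0 °C) should go para to the silyloxy group, whose bulk shields both of its ortho positions, to give 2-bromo-1,3-bis(benzyloxy)-5-(triisopropylsilyloxy)benzene F8. Exchange with n-BuLi at −78 °C, which is faster than benzylic deprotonation, gives 6, trapped with the same borate to give 7.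

**Step 12.** The likely failure is over-reduction: saturation of C2''=C3'', hydrogenolysis of the benzylic C2–O1 bond or reduction of the C4 ketone before the last hindered benzyl ether has gone. The fallback replaces hydrogenolysis by Lewis-acid debenzylation with a cation scavenger (BCl3, pentamethylbenzene, CH2Cl2, −78 °C); it sets out from 17 and arrives directly at 18, and it makes no new compound (F0).

## Further compounds

F1 | step 9 | (E)-1-[4-(benzyloxy)phenyl]-3-[2,4-bis(benzyloxy)-6-hydroxy-3-(5,7,4'-tri-O-benzylapigenin-8-yl)phenyl]prop-2-en-1-one | O=C(/C=C/c1c(O)cc(OCc2ccccc2)c(-c2c(OCc3ccccc3)cc(OCc3ccccc3)c3c(=O)cc(-c4ccc(OCc5ccccc5)cc4)oc23)c1OCc1ccccc1)c1ccc(OCc2ccccc2)cc1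
F2 | step 9 | 1-[4-(benzyloxy)phenyl]-3-[2,4-bis(benzyloxy)-6-hydroxy-3-(5,7,4'-tri-O-benzylapigenin-8-yl)phenyl]propan-1-one | O=C(CCc1c(O)cc(OCc2ccccc2)c(-c2c(OCc3ccccc3)cc(OCc3ccccc3)c3c(=O)cc(-c4ccc(OCc5ccccc5)cc4)oc23)c1OCc1ccccc1)c1ccc(OCc2ccccc2)cc1
F3 | step 9 | (1R)-1-[4-(benzyloxy)phenyl]-3-[2,4-bis(benzyloxy)-6-hydroxy-3-(5,7,4'-tri-O-benzylapigenin-8-yl)phenyl]propan-1-ol | O[C@H](CCc1c(O)cc(OCc2ccccc2)c(-c2c(OCc3ccccc3)cc(OCc3ccccc3)c3c(=O)cc(-c4ccc(OCc5ccccc5)cc4)oc23)c1OCc1ccccc1)c1ccc(OCc2ccccc2)cc1
F4 | step 10 | 1-[2,4-bis(benzyloxy)-6-hydroxy-3-(5,7,4'-tri-O-benzylapigenin-8-yl)phenyl]prop-2-yn-1-ol (racemic carbinol) | C#CC(O)c1c(O)cc(OCc2ccccc2)c(-c2c(OCc3ccccc3)cc(OCc3ccccc3)c3c(=O)cc(-c4ccc(OCc5ccccc5)cc4)oc23)c1OCc1ccccc1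
F5 | step 10 | 1-[2,4-bis(benzyloxy)-6-hydroxy-3-(5,7,4'-tri-O-benzylapigenin-8-yl)phenyl]prop-2-yn-1-one | C#CC(=O)c1c(O)cc(OCc2ccccc2)c(-c2c(OCc3ccccc3)cc(OCc3ccccc3)c3c(=O)cc(-c4ccc(OCc5ccccc5)cc4)oc23)c1OCc1ccccc1
F6 | step 10 | 5,7-bis(benzyloxy)-6-{5,7-bis(benzyloxy)-2-[4-(benzyloxy)phenyl]-4-oxo-4H-chromen-8-yl}-4H-chromen-4-one | O=c1ccoc2cc(OCc3ccccc3)c(-c3c(OCc4ccccc4)cc(OCc4ccccc4)c4c(=O)cc(-c5ccc(OCc6ccccc6)cc5)oc34)c(OCc3ccccc3)c12
F7 | step 5 | [2,6-bis(benzyloxy)-4-(triisopropylsilyloxy)phenyl]zinc chloride | Cl[Zn]c1c(OCc2ccccc2)cc(O[Si](C(C)C)(C(C)C)C(C)C)cc1OCc1ccccc1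
F8 | step 4 | 2-bromo-1,3-bis(benzyloxy)-5-(triisopropylsilyloxy)benzene | Brc1c(OCc2ccccc2)cc(O[Si](C(C)C)(C(C)C)C(C)C)cc1OCc1ccccc1
F0 | step 12 | none | none
A1 | alternative 1 | 7-benzyloxy-8-[2,6-bis(benzyloxy)-4-(methoxymethoxy)phenyl]-2-[4-(benzyloxy)phenyl]-5-hydroxy-4H-chromen-4-one | O=c1cc(-c2ccc(OCc3ccccc3)cc2)oc2c(-c3c(OCc4ccccc4)cc(OCOC)cc3OCc3ccccc3)c(OCc3ccccc3)cc(O)c12
A2 | alternative 1 | 2-{[2,6-bis(benzyloxy)-4-(methoxymethoxy)phenyl](diazo)acetyl}-6-[4-(benzyloxy)phenyl]-4H-pyran-4-one | O=c1cc(-c2ccc(OCc3ccccc3)cc2)oc(C(=O)C(=[N+]=[N-])c2c(OCc3ccccc3)cc(OCOC)cc2OCc2ccccc2)c1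
A3 | alternative 1 | benzyl ethynyl ether | C#COCc1ccccc1
A4 | alternative 2 | 5,7-bis(benzyloxy)-2-[4-(benzyloxy)phenyl]-8-[2,6-bis(benzyloxy)-4-(triisopropylsilyloxy)phenyl]-4H-chromen-4-one | O=c1cc(-c2ccc(OCc3ccccc3)cc2)oc2c(-c3c(OCc4ccccc4)cc(O[Si](C(C)C)(C(C)C)C(C)C)cc3OCc3ccccc3)c(OCc3ccccc3)cc(OCc3ccccc3)c12
A5 | alternative 2 | 3,5-bis(benzyloxy)-2-[2,6-bis(benzyloxy)-4-(triisopropylsilyloxy)phenyl]-6-iodophenol | Oc1c(I)c(OCc2ccccc2)cc(OCc2ccccc2)c1-c1c(OCc2ccccc2)cc(O[Si](C(C)C)(C(C)C)C(C)C)cc1OCc1ccccc1
A6 | alternative 2 | 1-(benzyloxy)-4-ethynylbenzene | C#Cc1ccc(OCc2ccccc2)cc1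
A7 | alternative 2 | carbon monoxide | [C-]#[O+]
A8 | alternative 3 | (2S)-7-benzyloxy-2-[4-(benzyloxy)phenyl]-6-{5,7-bis(benzyloxy)-2-[4-(benzyloxy)phenyl]-4-oxo-4H-chromen-8-yl}-5-(tert-butyldimethylsilyloxy)-2,3-dihydro-4H-chromen-4-one | O=C1C[C@@H](c2ccc(OCc3ccccc3)cc2)Oc2cc(OCc3ccccc3)c(-c3c(OCc4ccccc4)cc(OCc4ccccc4)c4c(=O)cc(-c5ccc(OCc6ccccc6)cc5)oc34)c(O[Si](C)(C)C(C)(C)C)c21
A9 | alternative 3 | 8-{2-benzyloxy-4-[(4-benzyloxybenzyl)oxy]-6-(tert-butyldimethylsilyloxy)-5-(diazoacetyl)phenyl}-5,7-bis(benzyloxy)-2-[4-(benzyloxy)phenyl]-4H-chromen-4-one | [N-]=[N+]=CC(=O)c1c(OCc2ccc(OCc3ccccc3)cc2)cc(OCc2ccccc2)c(-c2c(OCc3ccccc3)cc(OCc3ccccc3)c3c(=O)cc(-c4ccc(OCc5ccccc5)cc4)oc23)c1O[Si](C)(C)C(C)(C)C
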